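**Retrosynthetic overview**
1. Locants: the indenone is C1 (C=O), C2, C3, C3a, C4 (OH), C5, C6 (Me), C7 (OMe), C7a, with benzo ring A and five-membered ring C. Ring B is the benzophenone ring on C2: C1' (aroyl), C2' (OH), C3', C4' (Me), C5' (OMe), C6' (bonded to C2). Rings D (on C3) and E (on the ring B ketone) are the 2,6-dimethoxyphenyl groups.
2. Enabling feature: ring B is a hydroquinone monomethyl ether (C2'-OH para to C5'-OMe), and C6' lies ortho to C5' and β to both C2' and the aroyl C=O on C1'. The 4,4-dimethoxydienone (quinone monoketal) of ring B is therefore a doubly activated Michael acceptor exactly at C6'. It returns to the arene by loss of MeOH with OH and OMe already differentiated. On ring A, C1 and C3 are 1,4-related carbonyl carbons, so C2 can close ring C by aldol condensation.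
3. Key disconnections: C2–C6' (methyl ketone enolate plus quinone monoketal 7) and C2=C3 (aldol condensation). Both are made in step 9 from 15 and 7, together with re-aromatisation of ring B and loss of the only protecting group.
4. Both partners come from bromophenol 2. Monoketal 7 arises by esterification, anionic Fries rearrangement (C1'–CO bond) and oxidative dearomatisation. Ketone 15 arises by lithiation between Br and OMe (C7a–C1), Br–Li exchange (C3a–C3) and twofold oxidation.
5. Ring order: rings A, B, D and E are bought as arenes. Ring B is dearomatised in step 4 and re-aromatised in step 9. Ring C is formed last, in step 9.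

Key step: step 9

Remark on the chemistry: the target holds no stereocentre and its structure does not define the hindered C2–C6' axis, so no stereocontrol is planned. Compounds 11, 14, 17 and 19 are used as racemates or stereoisomer mixtures. Compounds 1, 3, 9 and 12 are taken to be catalogue compounds.

**Step 1**
Reactants: 1 4-methoxy-3-methylphenol
Product: 2 2-bromo-4-methoxy-5-methylphenol
Conditions: NBS (1.0 equiv), MeCN, 0 °C
Reagents that add atoms: N-bromosuccinimide, O=C1CCC(=O)N1Br
Why: Electrophilic aromatic bromination, in which the free OH directs ortho (its para position is blocked by OMe) and the ortho carbon para to the methyl group is both the more activated and the less hindered one.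

**Step 2**
Reactants: 2 2-bromo-4-methoxy-5-methylphenol; 3 2,6-dimethoxybenzoyl chloride
Product: 4 2-bromo-4-methoxy-5-methylphenyl 2,6-dimethoxybenzoate
Conditions: Et3N, DMAP (cat.), CH2Cl2, 0 °C to rt
Reagents that add atoms: none
Why: DMAP-catalysed esterification (nucleophilic acyl substitution) of the only acylable group of 2 with an acid chloride.

**Step 3**
Reactants: 4 2-bromo-4-methoxy-5-methylphenyl 2,6-dimethoxybenzoate
Product: 6 (2,6-dimethoxyphenyl)(2-hydroxy-5-methoxy-4-methylphenyl)methanone, via aryllithium 5 (not isolated)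
Conditions: n-BuLi (1.1 equiv), THF, −78 to 0 °C; then 1 M HCl
Reagents that add atoms: none
Why: Anionic ortho-Fries rearrangement triggered by Br–Li exchange, in which exchange outruns attack of n-BuLi on the doubly ortho-substituted ester and aryllithium 5 takes over the neighbouring acyl group (1,3 O-to-C shift), placing the aroyl group at C1' without a Lewis acid that could cleave the methyl ethers.

**Step 4**
Reactants: 6 (2,6-dimethoxyphenyl)(2-hydroxy-5-methoxy-4-methylphenyl)methanone
Product: 7 2-(2,6-dimethoxybenzoyl)-4,4-dimethoxy-5-methylcyclohexa-2,5-dien-1-one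
Conditions: PhI(OAc)2 (1.1 equiv), MeOH, 0 °C; used promptly
Reagents that add atoms: methanol, CO
Why: Oxidative dearomatisation of a 4-methoxyphenol with a trivalent iodine reagent, in which MeOH captures the activated phenol at the methoxy-bearing para carbon to give the quinone monoketal, while the acyl-deactivated ring E is left alone.

**Step 5**
Reactants: 2 2-bromo-4-methoxy-5-methylphenol
Product: 8 1-bromo-5-methoxy-2-(methoxymethoxy)-4-methylbenzene
Conditions: MOMCl, iPr2NEt, CH2Cl2, 0 °C to rt
Reagents that add atoms: chloromethyl methyl ether, COCCl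
Why: O-alkylation of the phenol (Williamson type), with MOM chosen because it survives organolithium reagents and is lost in the acid phase of step 9.

**Step 6**
Reactants: 8 1-bromo-5-methoxy-2-(methoxymethoxy)-4-methylbenzene; 9 acetaldehyde
Product: 11 1-[2-bromo-6-methoxy-3-(methoxymethoxy)-5-methylphenyl]ethan-1-ol (racemic), via aryllithium 10 (not isolated)
Conditions: LiN(iPr)2 (1.1 equiv), THF, −78 °C; 9, −78 °C; AcOH quench
Reagents that add atoms: none
Why: Directed ortho-lithiation followed by 1,2-addition, in which the C–H between Br and OMe is the most acidic one of 8, the amide base does not exchange bromine, 10 is trapped at −78 °C before LiBr can be lost, and the racemic carbinol centre is erased in step 8.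

**Step 7**
Reactants: 11 1-[2-bromo-6-methoxy-3-(methoxymethoxy)-5-methylphenyl]ethan-1-ol; 12 2,6-dimethoxybenzaldehyde
Product: 14 1-{2-[(2,6-dimethoxyphenyl)(hydroxy)methyl]-6-methoxy-3-(methoxymethoxy)-5-methylphenyl}ethan-1-ol (diastereomer mixture), via lithiated alkoxide 13 (not isolated)
Conditions: n-BuLi (2.2 equiv), THF, −78 °C; 12, −78 to 0 °C; AcOH quench
Reagents that add atoms: none
Why: Deprotonation of the alcohol, Br–Li exchange and 1,2-addition of the MOM-chelated aryllithium to a non-enolisable aldehyde, where the diastereomer mixture is harmless because both carbinol centres are oxidised in step 8.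

**Step 8**
Reactants: 14 1-{2-[(2,6-dimethoxyphenyl)(hydroxy)methyl]-6-methoxy-3-(methoxymethoxy)-5-methylphenyl}ethan-1-ol
Product: 15 1-[2-(2,6-dimethoxybenzoyl)-6-methoxy-3-(methoxymethoxy)-5-methylphenyl]ethan-1-one
Conditions: Dess–Martin periodinane (3 equiv), pyridine, CH2Cl2, 0 °C to rt
Reagents that add atoms: none
Why: Dess–Martin oxidation of both secondary benzylic alcohols, in which pyridine buffers the acetic acid so that the ionisable benzhydrol and the MOM ether survive, and any cyclic hemiketal of the half-oxidised stage stays in equilibrium with its open form and is oxidised on.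

**Step 9**
Reactants: 15 1-[2-(2,6-dimethoxybenzoyl)-6-methoxy-3-(methoxymethoxy)-5-methylphenyl]ethan-1-one; 7 2-(2,6-dimethoxybenzoyl)-4,4-dimethoxy-5-methylcyclohexa-2,5-dien-1-one
Product: 21 acredinone A, via lithium enolate 16 (not isolated), via Michael adduct 17 (not isolated), via triketone 18 (not isolated), via aldol 19 (not isolated), via MOM ether 20 (not isolated)
Conditions: LiN(SiMe3)2 (1.1 equiv), THF, −78 °C; 7, −78 to 0 °C; then anhydrous HCl in MeOH, 0 to 50 °C
Reagents that add atoms: none
Why: Proposed new method: enolate 16 should attack through its CH2 carbon at C6' of 7, the only unsubstituted ring carbon that is β to both the dienone C=O and the aroyl C=O (the other enone terminus C4' is singly activated and carries methyl), to give the chelated lithium 1,3-diketonate of 17, and should 16 first close reversibly onto its own C3 ketone, retro-aldol or Michael addition of the closed form leads to the same end product. Anhydrous HCl in MeOH then ionises the allylic ketal of 17, and loss of MeOH, loss of the C6' proton and tautomerisation re-aromatise ring B to 18, which sets free the C2' phenol and leaves the C5' methyl ether, while the absence of water keeps the ketal from hydrolysing to a hydroquinone. The C2 methylene of 18, now flanked by C1=O and ring B, enolises and closes ring C on the C3 ketone by a 5-(enolexo)-exo-trig aldol addition to 19; the ring B ketone could only be reached through a four-membered ring, and O-cyclisation of the 1,5-diketone to a 2-benzopyrylium ion is reversible in MeOH. The tertiary, doubly benzylic carbinol of 19, whose cation is stabilised by ring D, loses water irreversibly to indenone 20, and the same acid transacetalises the MOM ether to give 21. The closest known reaction types are the Michael addition of stabilised carbanions to quinone monoketals with acid aromatisation (a formal α-arylation of a carbonyl compound) and the cyclodehydration of 2-(arylacetyl)benzophenones to 2,3-diarylindenones; new are the plain ketone enolate, the 2-aroyl monoketal and the telescoping of all events. No stereocentre remains, since those of 17 and 19 are erased by aromatisation and dehydration.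

**Compound list**
1 | 4-methoxy-3-methylphenol | COc1ccc(O)cc1C | starting material
2 | 2-bromo-4-methoxy-5-methylphenol | COc1cc(Br)c(O)cc1C | intermediate
3 | 2,6-dimethoxybenzoyl chloride | COc1cccc(OC)c1C(=O)Cl | starting material
4 | 2-bromo-4-methoxy-5-methylphenyl 2,6-dimethoxybenzoate | COc1cc(Br)c(OC(=O)c2c(OC)cccc2OC)cc1C | intermediate
5 | 2-lithio-4-methoxy-5-methylphenyl 2,6-dimethoxybenzoate | COc1cc([Li])c(OC(=O)c2c(OC)cccc2OC)cc1C | intermediate
6 | (2,6-dimethoxyphenyl)(2-hydroxy-5-methoxy-4-methylphenyl)methanone | COc1cccc(OC)c1C(=O)c1cc(OC)c(C)cc1O | intermediate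
7 | 2-(2,6-dimethoxybenzoyl)-4,4-dimethoxy-5-methylcyclohexa-2,5-dien-1-one | COc1cccc(OC)c1C(=O)C1=CC(OC)(OC)C(C)=CC1=O | intermediate
8 | 1-bromo-5-methoxy-2-(methoxymethoxy)-4-methylbenzene | COCOc1cc(C)c(OC)cc1Br | intermediate
9 | acetaldehyde | CC=O | starting material
10 | [2-bromo-6-methoxy-3-(methoxymethoxy)-5-methylphenyl]lithium | COCOc1cc(C)c(OC)c([Li])c1Br | intermediate
11 | 1-[2-bromo-6-methoxy-3-(methoxymethoxy)-5-methylphenyl]ethan-1-ol (racemic) | COCOc1cc(C)c(OC)c(C(C)O)c1Br | intermediate
12 | 2,6-dimethoxybenzaldehyde | COc1cccc(OC)c1C=O | starting material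
13 | lithium 1-[2-lithio-6-methoxy-3-(methoxymethoxy)-5-methylphenyl]ethan-1-olate | COCOc1cc(C)c(OC)c(C(C)O[Li])c1[Li] | intermediate
14 | 1-{2-[(2,6-dimethoxyphenyl)(hydroxy)methyl]-6-methoxy-3-(methoxymethoxy)-5-methylphenyl}ethan-1-ol (diastereomer mixture) | COCOc1cc(C)c(OC)c(C(C)O)c1C(O)c1c(OC)cccc1OC | intermediate
15 | 1-[2-(2,6-dimethoxybenzoyl)-6-methoxy-3-(methoxymethoxy)-5-methylphenyl]ethan-1-one | COCOc1cc(C)c(OC)c(C(C)=O)c1C(=O)c1c(OC)cccc1OC | intermediate
16 | lithium enolate of 15 | COCOc1cc(C)c(OC)c(C(=C)O[Li])c1C(=O)c1c(OC)cccc1OC | intermediate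
17 | 2-(2,6-dimethoxybenzoyl)-3-{2-[2-(2,6-dimethoxybenzoyl)-6-methoxy-3-(methoxymethoxy)-5-methylphenyl]-2-oxoethyl}-4,4-dimethoxy-5-methylcyclohex-5-en-1-one (formed as its lithium diketonate, stereoisomer mixture) | COCOc1cc(C)c(OC)c(C(=O)CC2C(C(=O)c3c(OC)cccc3OC)C(=O)C=C(C)C2(OC)OC)c1C(=O)c1c(OC)cccc1OC | intermediate
18 | 1-[2-(2,6-dimethoxybenzoyl)-6-methoxy-3-(methoxymethoxy)-5-methylphenyl]-2-[2-(2,6-dimethoxybenzoyl)-3-hydroxy-6-methoxy-5-methylphenyl]ethan-1-one | COCOc1cc(C)c(OC)c(C(=O)Cc2c(OC)c(C)cc(O)c2C(=O)c2c(OC)cccc2OC)c1C(=O)c1c(OC)cccc1OC | intermediate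
19 | 2-[2-(2,6-dimethoxybenzoyl)-3-hydroxy-6-methoxy-5-methylphenyl]-3-(2,6-dimethoxyphenyl)-3-hydroxy-7-methoxy-4-(methoxymethoxy)-6-methyl-2,3-dihydro-1H-inden-1-one (stereoisomer mixture) | COc1cccc(OC)c1C(=O)c1c(O)cc(C)c(OC)c1C1C(=O)c2c(OC)c(C)cc(OCOC)c2C1(O)c1c(OC)cccc1OC | intermediate
20 | acredinone A 4-O-methoxymethyl ether | COc1cccc(OC)c1C(=O)c1c(O)cc(C)c(OC)c1C1=C(c2c(OC)cccc2OC)c2c(OCOC)cc(C)c(OC)c2C1=O | intermediate
21 | acredinone A | COc1cccc(OC)c1C(=O)c1c(O)cc(C)c(OC)c1C1=C(c2c(OC)cccc2OC)c2c(O)cc(C)c(OC)c2C1=O | target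

**Total step count:** 9
**Longest linear sequence:** 6 steps (1, 5, 6, 7, 8, 9)

**Steps most likely to fail**

1. Step 9 (Proposed new method).
- What may go wrong: 1,2-addition or proton transfer in place of conjugate addition, irreversible self-condensation of the enolate partner before it meets 7, or stalling of the ring closure in the acid phase.
- The fallback uses known chemistry, sets out from 8 and 12, and comes back at 21.
- Aryllithium 10, made from 8 as in step 6, is quenched with I2 to give 2-bromo-3-iodo-4-methoxy-1-(methoxymethoxy)-5-methylbenzene F1.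
- A twofold Stille coupling of F1 with half an equivalent of bis(tributylstannyl)acetylene (Pd(PPh3)4, CuI, DMF, 60 °C) is selective for C–I over C–Br. It should give bis[2-bromo-6-methoxy-3-(methoxymethoxy)-5-methylphenyl]acetylene F2, whose alkyne carbons are the future C1 and C2.
- Twofold Br–Li exchange (n-BuLi, THF, −78 °C) gives the dilithiated tolane F3, which adds to two equivalents of 12 to give the tolane diol F4.
- Dess–Martin oxidation gives the twofold-symmetric bis(2,6-dimethoxybenzoyl)tolane F5.
- Ketone-assisted alkyne hydration (NaAuCl4 cat., aqueous MeOH) gives the bis-MOM triketone F6. Because of the symmetry, either alkyne carbon leads to the same compound.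
- K2CO3 in MeOH closes ring C by aldol condensation to acredinone A bis-MOM ether F7, and methanolic HCl gives 21.

2. Step 4.
- What may go wrong: sluggish oxidation of the hydrogen-bonded, acyl-deactivated phenol, conjugate addition of MeOH to the doubly activated double bond, or decay of the monoketal on isolation.
- The fallback sets out from 6 and 16 and comes back at 20.
- Phenol 6 is oxidised with (NH4)2Ce(NO3)6 in aqueous MeCN (oxidative demethylation of a 4-methoxyphenol) to 2-(2,6-dimethoxybenzoyl)-5-methyl-1,4-benzoquinone F8.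
- Enolate 16 is silylated with Me3SiCl to the trimethylsilyl enol ether of 15 F9.
- F9 should add without catalyst to the ring carbon of F8 next to the aroyl group (Mukaiyama–Michael addition, the usual site for 2-acylquinones).
- Tautomerisation and loss of silicon on work-up give the hydroquinone triketone F10.
- MeI (1 equiv) and K2CO3 in acetone methylate the free C5' hydroxyl and leave the ketone-chelated C2' hydroxyl untouched. The same base closes ring C, which gives 20.
- Methanolic HCl then gives 21 as in step 9.

3. Step 6.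
- What may go wrong: loss of LiBr to an aryne, migration of bromine between aryllithiums, or deprotonation next to the MOM ether.
- The fallback avoids a bromine next to the carbanion, sets out from 1 and 9, and comes back at 14.
- MgCl2-mediated ortho-formylation of 1 (MgCl2, Et3N, paraformaldehyde, MeCN, reflux) gives 2-hydroxy-5-methoxy-4-methylbenzaldehyde F11.
- MOMCl and iPr2NEt give 5-methoxy-2-(methoxymethoxy)-4-methylbenzaldehyde F12.
- LiN(Me)CH2CH2NMe2 adds to the aldehyde to give the lithium α-amino alkoxide F13.
- n-BuLi deprotonates F13 at the carbon between the masked aldehyde and OMe, which gives the ring-lithiated α-amino alkoxide F14.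
- Addition to 9 and aqueous work-up give 4-methoxy-7-(methoxymethoxy)-3,5-dimethyl-1,3-dihydro-2-benzofuran-1-ol F15.
- 2,6-Dimethoxyphenyllithium F16 (from 1,3-dimethoxybenzene and n-BuLi, 2.2 equiv) opens this lactol and adds to the freed aldehyde, which gives 14.

**Further compounds**
F1 | step 9 | 2-bromo-3-iodo-4-methoxy-1-(methoxymethoxy)-5-methylbenzene | COCOc1cc(C)c(OC)c(I)c1Br
F2 | step 9 | bis[2-bromo-6-methoxy-3-(methoxymethoxy)-5-methylphenyl]acetylene | COCOc1cc(C)c(OC)c(C#Cc2c(OC)c(C)cc(OCOC)c2Br)c1Br
F3 | step 9 | dilithiated tolane | COCOc1cc(C)c(OC)c(C#Cc2c(OC)c(C)cc(OCOC)c2[Li])c1[Li]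
F4 | step 9 | tolane diol (stereoisomer mixture) | COCOc1cc(C)c(OC)c(C#Cc2c(OC)c(C)cc(OCOC)c2C(O)c2c(OC)cccc2OC)c1C(O)c1c(OC)cccc1OC
F5 | step 9 | twofold-symmetric bis(2,6-dimethoxybenzoyl)tolane | COCOc1cc(C)c(OC)c(C#Cc2c(OC)c(C)cc(OCOC)c2C(=O)c2c(OC)cccc2OC)c1C(=O)c1c(OC)cccc1OC
F6 | step 9 | bis-MOM triketone | COCOc1cc(C)c(OC)c(C(=O)Cc2c(OC)c(C)cc(OCOC)c2C(=O)c2c(OC)cccc2OC)c1C(=O)c1c(OC)cccc1OC
F7 | step 9 | acredinone A bis-MOM ether | COCOc1cc(C)c(OC)c(C2=C(c3c(OC)cccc3OC)c3c(OCOC)cc(C)c(OC)c3C2=O)c1C(=O)c1c(OC)cccc1OC
F8 | step 4 | 2-(2,6-dimethoxybenzoyl)-5-methyl-1,4-benzoquinone | COc1cccc(OC)c1C(=O)C1=CC(=O)C(C)=CC1=O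
F9 | step 4 | trimethylsilyl enol ether of 15 | COCOc1cc(C)c(OC)c(C(=C)O[Si](C)(C)C)c1C(=O)c1c(OC)cccc1OC
F10 | step 4 | hydroquinone triketone | COCOc1cc(C)c(OC)c(C(=O)Cc2c(O)c(C)cc(O)c2C(=O)c2c(OC)cccc2OC)c1C(=O)c1c(OC)cccc1OC
F11 | step 6 | 2-hydroxy-5-methoxy-4-methylbenzaldehyde | COc1cc(C=O)c(O)cc1C
F12 | step 6 | 5-methoxy-2-(methoxymethoxy)-4-methylbenzaldehyde | COCOc1cc(C)c(OC)cc1C=O
F13 | step 6 | lithium α-amino alkoxide | COCOc1cc(C)c(OC)cc1C(O[Li])N(C)CCN(C)C
F14 | step 6 | ring-lithiated α-amino alkoxide | COCOc1cc(C)c(OC)c([Li])c1C(O[Li])N(C)CCN(C)C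
F15 | step 6 | 4-methoxy-7-(methoxymethoxy)-3,5-dimethyl-1,3-dihydro-2-benzofuran-1-ol (stereoisomer mixture) | COCOc1cc(C)c(OC)c2C(C)OC(O)c12
F16 | step 6 | 2,6-dimethoxyphenyllithium | [Li]c1c(OC)cccc1OC
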